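Labdane numbering is used for the target and all intermediates: decalin C1–C10, CH3-17 on C8, side chain C11–C16, ether oxygen between C8 and C15.

**Plan**
Cuts: first the acetate and the C11=C12 bond of the oxocane (ring-closing metathesis); then the C8–O bond together with C7, which is taken out of ring B as a carbene carbon. This leaves a trans-fused 2-methylcyclopentene and a chiral side-chain alcohol.
Enabling feature: in ring B the fully substituted ether carbon C8 sits next to the unsubstituted C7, so C6–C7–C8 is the capture product of an allyl cation; that cation forms when a dibromocyclopropane fused to C6=C8 of a five-membered precursor opens.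
Forward order: ring A is bought as 2,2,6-trimethylcyclohexanone; the five-membered ring is annulated (Pd allylation, Wacker oxidation, aldol condensation); ring B arises by one-carbon ring expansion with simultaneous C8–O bond formation; the oxocane is closed last.
Stereochemistry: C10 from the enantioselective decarboxylative allylation; C5 from dissolving-metal reduction; C9 by equilibration next to the ketone; C8 from α-face capture of the cation anti to the C10 methyl; C13 from an Ir-catalysed asymmetric allylic alkylation in the side-chain fragment.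

Key step: step 15

Assumption: the ligand enantiomers named in steps 2 and 6 are those that give the configurations drawn (otherwise the mirror-image ligand is used), and compound 1 is taken as commercially available.

**Route**

Step 1
Reactants: 1 (E)-4-(benzyloxy)but-2-en-1-ol
Product: 2 (E)-4-(benzyloxy)but-2-en-1-yl methyl carbonate
Conditions: ClCO2Me, pyridine, CH2Cl2, 0 °C
Reagents that add atoms: methyl chloroformate, COC(=O)Cl
Why: Acylation of the primary allylic alcohol (carbonate formation) installs the leaving group for the allylic substitution and touches no stereocentre.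

Step 2
Reactants: 2 (E)-4-(benzyloxy)but-2-en-1-yl methyl carbonate
Product: 3 dimethyl 2-[(2R)-1-(benzyloxy)but-3-en-2-yl]propanedioate
Conditions: dimethyl malonate, [Ir(cod)Cl]2 (2 mol %), (Sa,S,S)-binaphthol-derived N,N-bis(1-phenylethyl)phosphoramidite (4 mol %), TBD (8 mol %), THF, 25 °C
Reagents that add atoms: dimethyl malonate, COC(=O)CC(=O)OC
Why: Iridium-catalysed asymmetric allylic alkylation is branched-selective, so the malonate attacks the substituted allyl terminus under ligand control and sets the future C13 stereocentre, the methoxide released from the carbonate serving as base.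

Step 3
Reactants: 3 dimethyl 2-[(2R)-1-(benzyloxy)but-3-en-2-yl]propanedioate
Product: 4 methyl (3S)-3-[(benzyloxy)methyl]pent-4-enoate
Conditions: LiCl, H2O, DMSO, 150 °C
Reagents that add atoms: none
Why: Krapcho dealkoxycarbonylation (chloride attacks one ester methyl, the carboxylate loses CO2) removes one ester, and the stereocentre is not α to a carbonyl group and cannot epimerise.

Step 4
Reactants: 4 methyl (3S)-3-[(benzyloxy)methyl]pent-4-enoate
Product: 5 (3S)-3-[(benzyloxy)methyl]pent-4-en-1-ol
Conditions: LiAlH4, THF, 0 °C
Reagents that add atoms: none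
Why: Hydride reduction of the ester gives the primary alcohol that becomes the C15–O unit, while the alkene, the benzyl ether and the stereocentre are inert.

Step 5
Reactants: 6 2,2,6-trimethylcyclohexan-1-one
Product: 7 allyl 2,6,6-trimethylcyclohex-1-en-1-yl carbonate
Conditions: LiN(SiMe3)2, THF, 0 °C; TMEDA, allyl chloroformate, −78 → 25 °C
Reagents that add atoms: allyl chloroformate, C=CCOC(=O)Cl
Why: Deprotonation of the only α-CH and O-acylation of the tetrasubstituted lithium enolate (enol carbonate formation) give the substrate for the decarboxylative allylation.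

Step 6
Reactants: 7 allyl 2,6,6-trimethylcyclohex-1-en-1-yl carbonate
Product: 8 (2R)-2-allyl-2,6,6-trimethylcyclohexan-1-one
Conditions: Pd2(dba)3 (2.5 mol %), (R)-t-BuPHOX (6 mol %), THF, 25 °C
Reagents that add atoms: none
Why: Palladium-catalysed decarboxylative asymmetric allylic alkylation (Tsuji allylation with a chiral phosphinooxazoline) ionises the enol carbonate to a π-allylpalladium enolate that recombines under ligand control and sets the quaternary C10 stereocentre.

Step 7
Reactants: 8 (2R)-2-allyl-2,6,6-trimethylcyclohexan-1-one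
Product: 9 (2R)-2,6,6-trimethyl-2-(2-oxopropyl)cyclohexan-1-one
Conditions: PdCl2 (10 mol %), Cu(OAc)2 (25 mol %), O2 (1 atm), DMA/H2O, 25 °C
Reagents that add atoms: water, O
Why: Tsuji–Wacker oxidation converts the terminal alkene into the methyl ketone with Markovnikov regiochemistry and leaves the quaternary centre untouched.

Step 8
Reactants: 9 (2R)-2,6,6-trimethyl-2-(2-oxopropyl)cyclohexan-1-one
Product: 10 (7aR)-4,4,7a-trimethyl-1,4,5,6,7,7a-hexahydro-2H-inden-2-one
Conditions: KOH, xylenes, 110 °C, Dean–Stark
Reagents that add atoms: none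
Why: Intramolecular aldol condensation of the methyl ketone enolate onto the ring ketone, followed by dehydration, closes the five-membered ring as the conjugated cyclopentenone (C8=O, C6=C5).

Step 9
Reactants: 10 (7aR)-4,4,7a-trimethyl-1,4,5,6,7,7a-hexahydro-2H-inden-2-one
Product: 11 (1S,7aR)-1-allyl-4,4,7a-trimethyl-1,4,5,6,7,7a-hexahydro-2H-inden-2-one (expected major epimer; the 1R epimer is carried along)
Conditions: LiN(iPr)2, THF, −78 °C; allyl bromide, DMPU, −78 → 0 °C
Reagents that add atoms: allyl bromide, C=CCBr
Why: Kinetic deprotonation can only occur at the α′-CH2 (C9) because the γ-position is quaternary, and SN2 alkylation of the cross-conjugated enolate attaches C11, the new centre forming mainly anti to the angular methyl and being corrected in step 10.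

Step 10
Reactants: 11 (1S,7aR)-1-allyl-4,4,7a-trimethyl-1,4,5,6,7,7a-hexahydro-2H-inden-2-one
Product: 13 (1R,3aS,7aS)-1-allyl-4,4,7a-trimethyloctahydro-2H-inden-2-one, via 1-epi ketone 12 (not isolated)
Conditions: Li, NH3/THF, t-BuOH (1 equiv), −78 °C; NH4Cl; then NaOMe (cat.), MeOH, 25 °C
Reagents that add atoms: none
Why: Dissolving-metal (Birch-type) conjugate reduction protonates C5 on the α face, away from the syn-axial methyl groups on C10 and C4, to give the trans ring fusion, and base epimerisation through the enol then places the C9 allyl group pseudo-equatorial and cis to the angular methyl, as for 17β side chains of steroids.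

Step 11
Reactants: 13 (1R,3aS,7aS)-1-allyl-4,4,7a-trimethyloctahydro-2H-inden-2-one
Product: 14 (1R,3aS,7aS)-1-allyl-4,4,7a-trimethyl-3a,4,5,6,7,7a-hexahydro-1H-inden-2-yl trifluoromethanesulfonate
Conditions: KN(SiMe3)2, THF, −78 °C; PhNTf2, −78 → 0 °C
Reagents that add atoms: N-phenylbis(trifluoromethanesulfonimide), O=S(=O)(N(c1ccccc1)S(=O)(=O)C(F)(F)F)C(F)(F)F
Why: Kinetic deprotonation with the bulky amide occurs at the less hindered CH2 (C6) and not at the C9 methine, and O-triflation of the enolate fixes the C6=C8 double bond regiospecifically.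

Step 12
Reactants: 14 enol triflate
Product: 15 1β-allyl-2,4,4,7aβ-tetramethyl-3aα,4,5,6,7,7a-hexahydro-1H-indene (trans-fused; C6=C8 alkene carrying CH3-17)
Conditions: MeMgBr, Fe(acac)3 (5 mol %), THF/NMP, −30 → 0 °C
Reagents that add atoms: methylmagnesium bromide, C[Mg]Br
Why: Iron-catalysed Kumada cross-coupling of the alkenyl triflate installs CH3-17 with retention of the double-bond position and does not touch the isolated allyl group.

Step 13
Reactants: 15 allyl methylcyclopentene
Product: 16 1β-[(E)-prop-1-en-1-yl]-2,4,4,7aβ-tetramethyl-3aα,4,5,6,7,7a-hexahydro-1H-indene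
Conditions: [Ir(cod)(PMePh2)2]PF6 (2 mol %, activated with H2), THF, 25 °C
Reagents that add atoms: none
Why: The cationic iridium hydride isomerises the terminal allyl group to the (E)-propenyl group by reversible insertion and β-hydride elimination, while the hindered trisubstituted ring alkene does not bind.

Step 14
Reactants: 16 propenyl methylcyclopentene
Product: 17 gem-dibromocyclopropane (CBr2 = C7 bridging C6 and C8 on the α face; 9β-(E)-propenyl; trans ring fusion), used at once without purification
Conditions: CHBr3 (1.3 equiv), KOtBu, pentane, −20 → 0 °C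
Reagents that add atoms: bromoform, BrC(Br)Br
Why: Dibromocarbene from α-elimination adds stereospecifically to the more electron-rich trisubstituted C6=C8 alkene from the α face, anti to the angular methyl and the C9 substituent, the 1,2-disubstituted propenyl alkene reacting much more slowly.

Step 15
Reactants: 17 gem-dibromocyclopropane; 5 (3S)-3-[(benzyloxy)methyl]pent-4-en-1-ol
Product: 19 tertiary allylic ether (trans-decalin with C6=C7 bearing Br on C7, C8 carrying β-CH3 and the α-O-[(3S)-3-(benzyloxymethyl)pent-4-en-1-yl] group, C9 carrying β-(E)-propenyl), via bromoallyl cation 18 (not isolated)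
Conditions: AgOTf (1.5 equiv), 5 (4 equiv), 2,6-di-tert-butyl-4-methylpyridine, CH2Cl2, −40 → 0 °C, dark
Reagents that add atoms: none
Why: AgOTf removes the endo bromide of 17 while the C6–C8 cyclopropane bond opens in a disrotatory two-electron electrocyclic process (Woodward–Hoffmann–DePuy), so that C7 is inserted between C6 and C8 and the five-membered ring becomes ring B as the 7-bromo C6–C7–C8 allyl cation 18, which alcohol 5 captures at C8. The closest known reaction type is the silver-promoted ring expansion of 6,6-dibromobicyclo[3.1.0]hexanes to 2-bromocyclohex-2-enyl ethers in the presence of alcohols. Ring B arises by one-carbon ring expansion and not by a cyclisation, so no mode of ring closure applies and no other ring is closed in this step. The new stereocentre C8 is controlled by the axial C10 methyl group, which shields the β face in a 1,3-syn relationship, so the alcohol enters from the α face and gives the 8α-ether with the 8β-methyl, as in the capture of C8 cations of drimanes and labdanes. The step needs capture at C8 and not at C6, and substitution and not elimination: the tertiary terminus carries more of the charge (as in solvolyses of dimethylallyl systems) and C6 is shielded by the 4,4-dimethyl group, while excess 5, low temperature and a hindered non-nucleophilic base hold back proton loss and re-ionisation of the tertiary allylic ether.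

Step 16
Reactants: 19 tertiary allylic ether
Product: 20 16-benzyloxy-7-bromo-8α,15-epoxylabda-6,11(Z)-diene (C13 as in 5)
Conditions: second-generation Hoveyda–Grubbs catalyst (10 mol %), toluene (2 mM), 80 °C
Reagents that add atoms: none
Why: Ring-closing olefin metathesis joins the terminal vinyl group and the propenyl group with loss of propene and closes the eight-membered ether as the Z-alkene, the trans-diequatorial C8–O and C9–C11 bonds holding the two chains gauche and the bromoalkene being inert to the ruthenium carbene.

Step 17
Reactants: 20 bromo diene oxocene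
Product: 21 (5S,8R,9R,10S,13R)-8,15-epoxylabdan-16-ol
Conditions: H2 (3 atm), Pd(OH)2/C, NaOAc, EtOAc/EtOH, 25 °C
Reagents that add atoms: none
Why: Heterogeneous hydrogenation saturates C11=C12, hydrogenolyses the C7–Br bond, saturates C6=C7 and cleaves the benzyl ether in one operation, NaOAc trapping HBr so that the tertiary ether survives, and no stereocentre is formed.

Step 18
Reactants: 21 (5S,8R,9R,10S,13R)-8,15-epoxylabdan-16-ol
Product: 22 (5S,8R,9R,10S,13R)-8,15-epoxylabdan-16-yl acetate
Conditions: Ac2O, pyridine, DMAP (cat.), CH2Cl2, 25 °C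
Reagents that add atoms: acetic anhydride, CC(=O)OC(C)=O
Why: DMAP-catalysed acylation of the primary alcohol gives the acetate, and the tertiary ether is inert.

**Compound list**
1 | (E)-4-(benzyloxy)but-2-en-1-ol | OC/C=C/COCc1ccccc1 | starting material
2 | (E)-4-(benzyloxy)but-2-en-1-yl methyl carbonate | COC(=O)OC/C=C/COCc1ccccc1 | intermediate
3 | dimethyl 2-[(2R)-1-(benzyloxy)but-3-en-2-yl]propanedioate | COC(=O)C(C(=O)OC)[C@H](COCc1ccccc1)C=C | intermediate
4 | methyl (3S)-3-[(benzyloxy)methyl]pent-4-enoate | COC(=O)C[C@H](COCc1ccccc1)C=C | intermediate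
5 | (3S)-3-[(benzyloxy)methyl]pent-4-en-1-ol | OCC[C@H](COCc1ccccc1)C=C | intermediate
6 | 2,2,6-trimethylcyclohexan-1-one | CC1CCCC(C)(C)C1=O | starting material
7 | allyl 2,6,6-trimethylcyclohex-1-en-1-yl carbonate | C=CCOC(=O)OC1=C(C)CCCC1(C)C | intermediate
8 | (2R)-2-allyl-2,6,6-trimethylcyclohexan-1-one | C=CC[C@@]1(C)CCCC(C)(C)C1=O | intermediate
9 | (2R)-2,6,6-trimethyl-2-(2-oxopropyl)cyclohexan-1-one | CC(=O)C[C@@]1(C)CCCC(C)(C)C1=O | intermediate
10 | (7aR)-4,4,7a-trimethyl-1,4,5,6,7,7a-hexahydro-2H-inden-2-one | O=C1C[C@@]2(C)CCCC(C)(C)C2=C1 | intermediate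
11 | (1S,7aR)-1-allyl-4,4,7a-trimethyl-1,4,5,6,7,7a-hexahydro-2H-inden-2-one (major epimer) | O=C1C=C2C(C)(C)CCC[C@]2(C)[C@@H]1CC=C | intermediate
12 | (1S,3aS,7aS)-1-allyl-4,4,7a-trimethyloctahydro-2H-inden-2-one (1-epi ketone, not isolated) | O=C1C[C@H]2C(C)(C)CCC[C@]2(C)[C@@H]1CC=C | intermediate
13 | (1R,3aS,7aS)-1-allyl-4,4,7a-trimethyloctahydro-2H-inden-2-one | O=C1C[C@H]2C(C)(C)CCC[C@]2(C)[C@H]1CC=C | intermediate
14 | (1R,3aS,7aS)-1-allyl-4,4,7a-trimethyl-3a,4,5,6,7,7a-hexahydro-1H-inden-2-yl trifluoromethanesulfonate | O=S(=O)(OC1=C[C@H]2C(C)(C)CCC[C@]2(C)[C@H]1CC=C)C(F)(F)F | intermediate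
15 | 1β-allyl-2,4,4,7aβ-tetramethyl-3aα,4,5,6,7,7a-hexahydro-1H-indene | CC1=C[C@H]2C(C)(C)CCC[C@]2(C)[C@H]1CC=C | intermediate
16 | 1β-[(E)-prop-1-en-1-yl]-2,4,4,7aβ-tetramethyl-3aα,4,5,6,7,7a-hexahydro-1H-indene | CC1=C[C@H]2C(C)(C)CCC[C@]2(C)[C@H]1/C=C/C | intermediate
17 | gem-dibromocyclopropane, CBr2 (C7) bridging C6 and C8 on the α face, 9β-(E)-propenyl | BrC1(Br)[C@@H]2[C@H]3C(C)(C)CCC[C@]3(C)[C@@H](/C=C/C)[C@]12C | intermediate
18 | 7-bromo C6–C7–C8 allyl cation with ring B formed (not isolated) | C[C+]1C(Br)=C[C@H]2C(C)(C)CCC[C@]2(C)[C@H]1/C=C/C | intermediate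
19 | 7-bromo-Δ6 trans-decalin, 8β-CH3, 8α-O-[(3S)-3-(benzyloxymethyl)pent-4-en-1-yl], 9β-(E)-propenyl | C=C[C@@H](COCc1ccccc1)CCO[C@]1(C)C(Br)=C[C@H]2C(C)(C)CCC[C@]2(C)[C@H]1/C=C/C | intermediate
20 | 16-benzyloxy-7-bromo-8α,15-epoxylabda-6,11(Z)-diene | O1CC[C@H](COCc2ccccc2)/C=C\[C@@H]2[C@@]3(C)CCCC(C)(C)[C@@H]3C=C(Br)[C@@]12C | intermediate
21 | (5S,8R,9R,10S,13R)-8,15-epoxylabdan-16-ol | OC[C@H]1CCO[C@]2(C)CC[C@H]3C(C)(C)CCC[C@]3(C)[C@H]2CC1 | intermediate
22 | (5S,8R,9R,10S,13R)-8,15-epoxylabdan-16-yl acetate | CC(=O)OC[C@H]1CCO[C@]2(C)CC[C@H]3C(C)(C)CCC[C@]3(C)[C@H]2CC1 | target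

**Step count and risks**
Total steps: 18. Longest linear sequence: 14 steps (steps 5–18, from 6 to 22); the side-chain alcohol 5 takes 4 steps (steps 1–4).

Most likely to fail, step 15: cation 18 may be captured at C6, or may lose a proton (C9–H or CH3-17) to give dienes, because alcohol 5 is present in only a few equivalents. The fallback sets out from 17. Solvolysis with AgOTf and 2,6-lutidine in acetone/water, where the nucleophile is the solvent, should give the 7-bromo-8α-hydroxy tertiary allylic alcohol F1. Alcohol 5 is converted with Tf2O and 2,6-lutidine (CH2Cl2, −78 °C) into (3S)-3-[(benzyloxy)methyl]pent-4-en-1-yl trifluoromethanesulfonate F2. Williamson alkylation of the potassium alkoxide of F1 (KH, 18-crown-6, THF, −20 °C) with F2 then forms the C15–O bond and the route is rejoined at 19.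

Second, step 16: the ruthenium carbene may fail to engage the neopentyl-type C9 propenyl group, and the terminal vinyl groups may oligomerise by cross-metathesis. The fallback sets out from 19. Ozonolysis of the two side-chain alkenes (O3, CH2Cl2/MeOH, pyridine, −78 °C, Sudan Red as end-point indicator so that the electron-poor bromoalkene is spared; then Me2S) should give the C11,C12-dialdehyde F3. Intramolecular McMurry coupling (TiCl3, Zn–Cu couple, DME, reflux, slow addition at high dilution) joins C11 and C12 reductively and comes back to the route at 20.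

Third, step 10: the epimer equilibrium at C9 may not favour the β-allyl ketone enough, so that material is lost to the 1-epi ketone. The fallback sets out from 10. α′-Methylenation (paraformaldehyde, N-methylanilinium trifluoroacetate, THF, reflux) gives 4,4,7a-trimethyl-1-methylidene-1,4,5,6,7,7a-hexahydro-2H-inden-2-one F4. Conjugate addition of (CH2=CH)2CuLi to the exocyclic enone (THF, −78 °C), followed by kinetic protonation of the enolate from the α face, sets C9 and gives the (1R,7aR)-1-allyl enone F5. Li/NH3 reduction as in step 10, without the base treatment, then delivers 13.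

Further compounds
F1 | step 15 | 7-bromo-8α-hydroxy-8β-methyl-9β-[(E)-prop-1-enyl]-Δ6 trans-decalin (tertiary allylic alcohol) | O[C@]1(C)C(Br)=C[C@H]2C(C)(C)CCC[C@]2(C)[C@H]1/C=C/C
F2 | step 15 | (3S)-3-[(benzyloxy)methyl]pent-4-en-1-yl trifluoromethanesulfonate | C=C[C@@H](COCc1ccccc1)CCOS(=O)(=O)C(F)(F)F
F3 | step 16 | C11,C12-dialdehyde from ozonolysis of both side-chain alkenes of 19 | O=C[C@@H](COCc1ccccc1)CCO[C@]1(C)C(Br)=C[C@H]2C(C)(C)CCC[C@]2(C)[C@H]1C=O
F4 | step 10 | 4,4,7a-trimethyl-1-methylidene-1,4,5,6,7,7a-hexahydro-2H-inden-2-one (C7a as in 10) | O=C1C=C2C(C)(C)CCC[C@]2(C)C1=C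
F5 | step 10 | (1R,7aR)-1-allyl-4,4,7a-trimethyl-1,4,5,6,7,7a-hexahydro-2H-inden-2-one | O=C1C=C2C(C)(C)CCC[C@]2(C)[C@H]1CC=C
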